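5 questions are asked of 4 flasks, and they come down to how much free monomer can become monomer in chains.

| flask | free monomer | initiator | temperature | remark | time |
|---|---|---|---|---|---|
| Saturday's | 0.67 M | 2 mol% | −10 °C | run made earlier |  |
| Sunday's | 1.5 M | 2 mol% | 10 °C | run made earlier |  |
| Friday's | 1 M | 1 mol% | −10 °C | run made earlier |  |
| maple | 1.0 M | 2 mol% |  | at −5 °C until 50 min, from then on at 25 °C | 3.0 h |
| larch | 1.0 M | 2 mol% | 10 °C |  | 3.0 h |
| cedar | 1.0 M | 2 mol% | −5 °C |  | 3.0 h |
| elm | 1.0 M | 2 mol% | 25 °C |  | 3.0 h |

- the flask that comes out highest in amount of monomer in chains, in percent of the free monomer charged, or "all alike" when all lie within 1.5 percentage points (maple / larch / cedar / elm / all alike)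
- monomer in chains at the end, in percent of the free monomer charged, maple
- monomer in chains at the end, in percent of the free monomer charged, larch
- monomer in chains at the end, in percent of the free monomer charged, cedar
- monomer in chains at the end, in percent of the free monomer charged, elm

- Saturday's (time / h: monomer in chains / %, free monomer / %): 0.667: 2.7, 98.1; 1.00: 2.7, 98.6; 2.00: 4.1, 95.6; 2.50: 5.1, 94.1; 4.00: 12.2, 86.5; 6.00: 24.4, 75.5; 10.0: 44.1, 55.3
- Sunday's (time / h: monomer in chains / %, free monomer / %): 0.250: 14.3, 84.3; 0.417: 33.5, 65.9; 0.667: 54.3, 42.5; 1.00: 72.5, 25.5; 1.50: 81.7, 13.0; 2.50: 85.1, 6.3; 4.00: 84.5, 5.0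
- Friday's (time / h: monomer in chains / %, free monomer / %): 0.833: 0, 99.1; 2.50: 7.2, 92.0; 4.00: 13.2, 88.0; 6.00: 25.1, 75.1; 10.0: 41.9, 53.6

(standard deviation of a reading: 1 percentage point)



Sunday's table, read downward, shows where that conversion stops. Free monomer falls from 13.0% at 1.50 h to 6.3% at 2.50 h. The next step, to 5.0% at 4.00 h, is 1.3 percentage points, close to the scatter of 1 point. So Sunday's flask behaves like a tank at its steady level: the fast growth of chains and its reverse are taken as balanced.

If the reverse step does not depend on [free monomer], that balance holds a concentration rather than a share of the charge. This gives the floor, the [free monomer] left when growth and its reverse balance, also called the equilibrium monomer concentration. Taken from the one reading in the last row, the floor at 10 °C is estimated at 0.0750 M, and this estimate carries that reading's scatter.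

Larch runs at the same temperature but starts at 1.0 M, not 1.5 M. The same floor, as read, is therefore a larger share of its charge than in Sunday's flask, 7.50% against 5.0%. On larch's smaller charge, the scatter of the reading becomes 1.5 points.

The other column adds a second term. In Sunday's last row, chains and free monomer together leave 11 points unaccounted for. The reckoning made here carries that loss unchanged into larch, which leaves 82.0% in chains.

The forecast names larch as highest, with 69% for maple, 82% for larch, 30% for cedar and 67% for elm. For larch it says “about 10% free and 7% lost gives about 82%”. Its total matches the reckoning here, but its split differs: 10% free against 7.50%, and 7% lost against 11 points.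

The flasks end at 62.3% in maple, 81.9% in larch, 34.1% in cedar and 56.3% in elm, and larch comes out higher than the others.

    free monomer + living end → monomer in chains + living end, rate k1*[living end]*[free monomer] (k = 320 L mol⁻¹ h⁻¹, Ea = 62.0 kJ mol⁻¹)
    free monomer + initiator → living end + monomer in chains (k = 8.80 L mol⁻¹ h⁻¹, Ea = 70.0 kJ mol⁻¹)
    free monomer + monomer in chains → side product (k = 0.400 L mol⁻¹ h⁻¹, Ea = 80.0 kJ mol⁻¹)
    free monomer ⇌ dormant form (K = 5.90, k = 0.0500 h⁻¹, Ea = 103 kJ mol⁻¹, ΔH = −2.00 kJ mol⁻¹)
    monomer in chains + living end → free monomer + living end, rate k5*[living end] as long as [monomer in chains] is above zero (k = 48.0 h⁻¹, Ea = 82.0 kJ mol⁻¹)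
    (constants at 25 °C)

Larch ends at 81.9% in chains, with 11.0% free monomer at 3.00 h and 9.52% at 30.0 h. Its free monomer at the long time stands 2 points above the floor share read for it, and that share carries a scatter of 1.5 points. Cedar has the same charge but is held at −5 °C. Its free monomer goes down to 5.91% at 30.0 h, which is less than the share read at 10 °C by 1.6 points.

(Readings and results come from a simulation with made-up constants, and the scatter is random.)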